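Assumption: the target is the (R)-enantiomer (CIP order OAc > CH2Ar > C11H23 > H), and 3-methoxybenzylboronic acid pinacol ester and (−)-sparteine are taken as catalogue items.

**Retrosynthetic overview**
- The phenol OH is put in last by meta-selective aromatic C–H borylation/oxidation of a 3-methoxyphenyl precursor that already carries the acetate, so no phenol protecting group is needed.
- The acetate comes from the free (R)-carbinol by simple O-acylation.
- The C1–C2 bond and the stereocentre are made together by sparteine-controlled lithiation–borylation (1,2-metallate shift) between a C12 carbamate and a 3-methoxybenzylboronic ester, followed by C–B oxidation.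
- The carbamate comes from the C12 alcohol.
- No ring is formed: the benzene ring is bought. The obvious aryl-metal opening of (R)-1,2-epoxytridecane is deliberately not used.

**Route**

Step 1
Reactants: 1 1-dodecanol
Product: 2 dodecyl N,N-diisopropylcarbamate
Conditions: NaH (1.2 equiv), THF, 0 °C to rt; then iPr2NCOCl (1.1 equiv), 60 °C, 12 h
Reagents that add atoms: N,N-diisopropylcarbamoyl chloride, CC(C)N(C(C)C)C(Cl)=O
Why: O-acylation of the sodium alkoxide by the carbamoyl chloride (nucleophilic acyl substitution, Hoppe carbamate formation) installs the group that directs α-lithiation and later leaves; no stereocentre is involved.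

Step 2
Reactants: 2 dodecyl N,N-diisopropylcarbamate; 3 2-(3-methoxybenzyl)-4,4,5,5-tetramethyl-1,3,2-dioxaborolane
Product: 7 (R)-1-(3-methoxyphenyl)tridecan-2-ol, via lithiated carbamate 4 (not isolated), via boronate complex 5 (not isolated), via secondary boronic ester 6 (not isolated)
Conditions: s-BuLi (1.3 equiv), (−)-sparteine (1.3 equiv), Et2O, −78 °C, 5 h; 3 (1.3 equiv), −78 °C, 1 h; MgBr2·OEt2, reflux, 16 h; then 2 M NaOH, 30% H2O2, THF, 0 °C to rt
Reagents that add atoms: hydrogen peroxide, OO (the hydroxyl O of 7); sec-butyllithium, CCC(C)[Li] (Li of intermediates 4 and 5 only)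
Why: Hoppe–Aggarwal lithiation–borylation, in which s-BuLi/(−)-sparteine removes the pro-S α-proton to give the configurationally stable (S)-lithio carbamate 4, borylation by 3 proceeds with retention to ate complex 5, the Mg-promoted 1,2-metallate rearrangement (benzyl migrates anti to the departing carbamate, inversion) gives (R)-boronic ester 6, and C–B oxidation with retention gives the (R)-carbinol, so the chiral diamine sets the only stereocentre.

Step 3
Reactants: 7 (R)-1-(3-methoxyphenyl)tridecan-2-ol
Product: 8 (R)-1-(3-methoxyphenyl)tridecan-2-yl acetate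
Conditions: Ac2O (1.5 equiv), pyridine (3 equiv), DMAP (5 mol%), CH2Cl2, 0 °C to rt
Reagents that add atoms: acetic anhydride, CC(=O)OC(C)=O
Why: DMAP-catalysed acylation (nucleophilic catalysis) esterifies the secondary alcohol at oxygen without breaking the C–O bond, so the (R) configuration is retained, and the anisole is inert.

Step 4
Reactants: 8 (R)-1-(3-methoxyphenyl)tridecan-2-yl acetate
Product: 10 (R)-1-(3-hydroxy-5-methoxyphenyl)tridecan-2-yl acetate, via aryl boronic ester 9 (not isolated)
Conditions: [Ir(OMe)(cod)]2 (1.5 mol%), dtbpy (3 mol%), B2pin2 (1.0 equiv), THF, 80 °C, 16 h; evaporate; Oxone (1.1 equiv), acetone/H2O 1:1, rt, 15 min; aq. NaHSO3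
Reagents that add atoms: potassium peroxymonosulfate (Oxone), [K+].[O-]S(=O)(=O)OO (the phenol O of 10); bis(pinacolato)diboron, CC1(C)OB(OC1(C)C)B1OC(C)(C)C(C)(C)O1 (boron unit of intermediate 9 only)
Why: sterically governed Ir-catalysed aromatic C–H borylation (Hartwig–Miyaura/Smith–Maleczka one-pot phenol synthesis) goes to C5, the only ring C–H with no ortho substituent, and Oxone then converts C–B into C–OH by a boron-to-oxygen shift under near-neutral conditions that spare the acetate, the methyl ether and the remote stereocentre.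

**Compound list**
1 | 1-dodecanol | CCCCCCCCCCCCO | starting material
2 | dodecyl N,N-diisopropylcarbamate | CCCCCCCCCCCCOC(=O)N(C(C)C)C(C)C | intermediate
3 | 2-(3-methoxybenzyl)-4,4,5,5-tetramethyl-1,3,2-dioxaborolane | COc1cccc(CB2OC(C)(C)C(C)(C)O2)c1 | starting material
4 | (S)-1-lithiododecyl N,N-diisopropylcarbamate, (−)-sparteine-bound | CCCCCCCCCCC[C@H]([Li])OC(=O)N(C(C)C)C(C)C | intermediate
5 | lithium (S)-{1-[(diisopropylcarbamoyl)oxy]dodecyl}(3-methoxybenzyl)(pinacolato)borate | CCCCCCCCCCC[C@H]([B-]1(Cc2cccc(OC)c2)OC(C)(C)C(C)(C)O1)OC(=O)N(C(C)C)C(C)C.[Li+] | intermediate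
6 | (R)-2-[1-(3-methoxyphenyl)tridecan-2-yl]-4,4,5,5-tetramethyl-1,3,2-dioxaborolane | CCCCCCCCCCC[C@H](Cc1cccc(OC)c1)B1OC(C)(C)C(C)(C)O1 | intermediate
7 | (R)-1-(3-methoxyphenyl)tridecan-2-ol | CCCCCCCCCCC[C@H](Cc1cccc(OC)c1)O | intermediate
8 | (R)-1-(3-methoxyphenyl)tridecan-2-yl acetate | CCCCCCCCCCC[C@H](Cc1cccc(OC)c1)OC(C)=O | intermediate
9 | (R)-1-[3-methoxy-5-(4,4,5,5-tetramethyl-1,3,2-dioxaborolan-2-yl)phenyl]tridecan-2-yl acetate | CCCCCCCCCCC[C@H](Cc1cc(OC)cc(c1)B1OC(C)(C)C(C)(C)O1)OC(C)=O | intermediate
10 | (R)-1-(3-hydroxy-5-methoxyphenyl)tridecan-2-yl acetate (CNP0215596.1) | CCCCCCCCCCC[C@H](Cc1cc(O)cc(OC)c1)OC(C)=O | target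

**Step count**
Total steps: 4. Longest linear sequence: 4 (1 → 2 → 7 → 8 → 10).

**Three steps most likely to fail**

Step 2 is the main risk. A benzylic boronic ester can be deprotonated at the benzylic position by the lithiated carbamate, the 1,2-shift of the pinacol ate complex can stall, and the er may fall short. The fallback sets out from 1 and comes back at 7, and it trades the metallate shift for epoxide chemistry. Compound 1 is oxidised (TEMPO, NaOCl, KBr, CH2Cl2/H2O, 0 °C) to dodecanal F1. Corey–Chaykovsky methylenation (Me3S+ I−, NaH, DMSO/THF) gives racemic 2-undecyloxirane F2. Jacobsen hydrolytic kinetic resolution with (R,R)-(salen)Co(III)OAc (0.5 mol%) and 0.55 equiv H2O leaves (R)-2-undecyloxirane F3, the other enantiomer being hydrolysed and removed. The (R,R)/(R) pairing is quoted from memory, so the recovered epoxide should be confirmed by rotation or chiral GC before use. CuI-catalysed opening at the CH2 terminus with commercial 3-methoxyphenylmagnesium bromide (THF, −30 °C) then gives 7 with the stereocentre untouched.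

Step 4 is the second risk. Some borylation ortho to the small OMe group (C4) would give an isomeric phenol, and the oxidation must not touch the acetate. The fallback sets out from 2 and comes back at 10, and it replaces C–H oxidation by desymmetrisation of a symmetrical resorcinol dimethyl ether.
- Commercial 3,5-dimethoxybenzyl bromide is borylated (B2pin2, Pd(dba)2, P(4-MeOC6H4)3, KOAc, toluene, 50 °C) to 2-(3,5-dimethoxybenzyl)-4,4,5,5-tetramethyl-1,3,2-dioxaborolane F4.
- Compound 2 is lithiated exactly as in step 2 to 4 and combined with F4 to give the lithium boronate complex F5. This rearranges to the (R)-secondary boronic ester F6 and is oxidised in the same pot to (R)-1-(3,5-dimethoxyphenyl)tridecan-2-ol F7.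
- NaSEt in DMF at 140 °C removes one methyl group only, because the phenoxide formed shuts down the second cleavage, giving (R)-3-(2-hydroxytridecyl)-5-methoxyphenol F8.
- Ac2O/pyridine/DMAP gives the diacetate (R)-1-(3-acetoxy-5-methoxyphenyl)tridecan-2-yl acetate F9.
- Mild methanolysis (NH4OAc, MeOH, rt) cleaves only the aryl acetate and returns 10.

Step 1 is the third risk, and a small one. Acylation by the hindered carbamoyl chloride can be sluggish, and residual alcohol spoils the lithiation. The fallback sets out from 1 and comes back at 6 inside step 2, and it changes the carbenoid precursor from a carbamate to a hindered benzoate made by alcohol activation. Mitsunobu esterification of 1 with 2,4,6-triisopropylbenzoic acid (PPh3, DIAD, THF) gives dodecyl 2,4,6-triisopropylbenzoate F10. s-BuLi/(−)-sparteine (Et2O, −78 °C) gives (S)-1-lithiododecyl 2,4,6-triisopropylbenzoate F11 with the same sense of deprotonation. Addition of 3 gives the lithium boronate complex F12, which expels the benzoate on warming without a Lewis acid and delivers 6. Compound 6 is then oxidised to 7 as in step 2.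

**Further compounds**
F1 | step 2 | dodecanal | CCCCCCCCCCCC=O
F2 | step 2 | racemic 2-undecyloxirane | CCCCCCCCCCCC1CO1
F3 | step 2 | (R)-2-undecyloxirane | CCCCCCCCCCC[C@@H]1CO1
F4 | step 4 | 2-(3,5-dimethoxybenzyl)-4,4,5,5-tetramethyl-1,3,2-dioxaborolane | COc1cc(CB2OC(C)(C)C(C)(C)O2)cc(OC)c1
F5 | step 4 | lithium (S)-{1-[(diisopropylcarbamoyl)oxy]dodecyl}(3,5-dimethoxybenzyl)(pinacolato)borate | CCCCCCCCCCC[C@H]([B-]1(Cc2cc(OC)cc(OC)c2)OC(C)(C)C(C)(C)O1)OC(=O)N(C(C)C)C(C)C.[Li+]
F6 | step 4 | (R)-2-[1-(3,5-dimethoxyphenyl)tridecan-2-yl]-4,4,5,5-tetramethyl-1,3,2-dioxaborolane | CCCCCCCCCCC[C@H](Cc1cc(OC)cc(OC)c1)B1OC(C)(C)C(C)(C)O1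
F7 | step 4 | (R)-1-(3,5-dimethoxyphenyl)tridecan-2-ol | CCCCCCCCCCC[C@H](Cc1cc(OC)cc(OC)c1)O
F8 | step 4 | (R)-3-(2-hydroxytridecyl)-5-methoxyphenol | CCCCCCCCCCC[C@H](Cc1cc(O)cc(OC)c1)O
F9 | step 4 | (R)-1-(3-acetoxy-5-methoxyphenyl)tridecan-2-yl acetate | CCCCCCCCCCC[C@H](Cc1cc(OC(C)=O)cc(OC)c1)OC(C)=O
F10 | step 1 | dodecyl 2,4,6-triisopropylbenzoate | CCCCCCCCCCCCOC(=O)c1c(C(C)C)cc(C(C)C)cc1C(C)C
F11 | step 1 | (S)-1-lithiododecyl 2,4,6-triisopropylbenzoate, (−)-sparteine-bound | CCCCCCCCCCC[C@H]([Li])OC(=O)c1c(C(C)C)cc(C(C)C)cc1C(C)C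
F12 | step 1 | lithium (S)-{1-[(2,4,6-triisopropylbenzoyl)oxy]dodecyl}(3-methoxybenzyl)(pinacolato)borate | CCCCCCCCCCC[C@H]([B-]1(Cc2cccc(OC)c2)OC(C)(C)C(C)(C)O1)OC(=O)c1c(C(C)C)cc(C(C)C)cc1C(C)C.[Li+]
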